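(Readings and results come from a simulation with made-up constants; scatter was added.)

Before you fit anything, decide to read one number off the earlier runs: how the electrophile divides between its two ways out.

| flask | electrophile | nucleophile | remark | time |
|---|---|---|---|---|
| north-west | 0.20 M | 0.30 M | run made earlier |  |
| east | 0.20 M | 0.55 M | run made earlier |  |
| larch | 0.20 M | 0.240 M |  | 30 h |
| alder | 0.20 M | 0.310 M |  | 30 h |
| birch | 0.20 M | 0.410 M |  | 30 h |

| run | time / h | electrophile / % | target / % |
|---|---|---|---|
| north-west | 1.33 | 88 | 6 |
| north-west | 2.50 | 79 | 10 |
| north-west | 4.00 | 72 | 12 |
| north-west | 8.00 | 55 | 20 |
| north-west | 15.0 | 38 | 19 |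
| east | 1.33 | 83 | 12 |
| east | 2.50 | 72 | 19 |
| east | 4.00 | 63 | 23 |
| east | 8.00 | 40 | 28 |
| east | 15.0 | 24 | 21 |

(standard deviation of a reading: 1.5 percentage points)

- steps that have been proposed: electrophile + nucleophile -> acid set free + target; nucleophile + acid set free <-> protonated nucleophile; electrophile <-> dormant form; target -> over-reaction product
- what has gone from electrophile into another species counts as reacted, even if it can come back

1. part of the electrophile that has reacted at the end, larch
2. part of the electrophile that has reacted at the end, alder
3. part of the electrophile that has reacted at the end, birch
4. what raising the concentration of nucleophile from its lowest to its highest value here does to the part of the electrophile that has reacted (changes below 5 percentage points count as none) (it rises / it falls / no change)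

Electrophile leaves with nucleophile to target, or without nucleophile to the dormant form, so at an early reading the target divided by the rest of the electrophile gone gives a quotient r, a rough reading of how the two paths divide, with the even split, r equal to one, as the zero of the scale; but that rest also holds any over-reaction product, and target lost to it no longer counts as target, so r reads low. Dividing r by the nucleophile charge at 2.50 h and averaging the north-west and east runs gives the quotient per unit of nucleophile, 3.43 M⁻¹, a reading that carries the scatter of 1.5 percentage points. My own reckoning therefore puts r at 0.824 for larch and 1.41 for birch; both paths count as reacted, so r does not give the reacted part, but its rise says that the nucleophile path quickens with the charge beside a dormant path that does not use nucleophile, and so I expect the reacted part to be higher in birch than in larch.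

The forecast gives 70% for larch, 74% for alder and 78% for birch, with the trend it rises, on the ground that “electrophile left is about half of (electrophile + dormant)”.

The flasks give 71.3%, 76.5% and 82.6%, so the forecast holds: it rises, by 11 points.

    electrophile + nucleophile → acid set free + target (k = 5.19 × 10⁻⁵ M⁻¹ s⁻¹)
    nucleophile + acid set free ⇌ protonated nucleophile, settled at all times (K = 17000 M⁻¹)
    electrophile ⇌ dormant form (K = 1.10, k = 1.10 × 10⁻⁵ s⁻¹)
    target → over-reaction product (k = 2.45 × 10⁻⁵ s⁻¹)

In birch, where r stands at 1.41, above one, the half-life of electrophile by the nucleophile step at 6.14 h is 13 h, shorter than the 18 h by the forward dormant step alone, and birch ends with 58.9% in target and over-reaction product against 23.7% dormant. In a neighbouring flask, birch with 0.16 M of nucleophile, the same reckoning gives r of 0.549, below one, and there the dormant form ends at 36.1%, more than the 28.2% in target and over-reaction product.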